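**Assumption:** locants C1–C20 follow halimane numbering (acid carbon on C4, ring-fusion atoms C5 and C10, side chain on C9); the target is (4S,5S,8R,9S),13E.

**Retrosynthetic overview**
1. Target ⇒ O-propionylation and methyl ester cleavage ⇒ bicyclic hydroxy methyl ester.
2. Ring A (C4–C5 bond, C4 and C5 centres, Δ1(10) olefin) ⇒ cobalt-hydride (HAT) radical 6-endo cycloisomerisation of an α-alkyl acrylate tethered to C10 of a ring-B cyclohexene.
3. Tether ⇒ B-alkyl Suzuki coupling of the ring-B enol triflate with a diene ester made from vinyl Grignard and methyl 2-(bromomethyl)acrylate.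
4. Ring B with C8/C9 ⇒ 2-methylcyclohex-2-enone: Cu-catalysed asymmetric methyl addition, then Mukaiyama–Michael addition to methyl vinyl ketone; side chain by HWE/DIBAL.
5. Ring order: B comes from the enone; A is closed last, in the radical step.

**Step 1**
Reactants: 1 2-methylcyclohex-2-en-1-one
Product: 3 (R)-trimethyl[(2,3-dimethylcyclohex-1-en-1-yl)oxy]silane, via dimethylaluminium enolate 2 (not isolated)
Conditions: Me3Al, CuTC (2 mol%), chiral phosphoramidite (4 mol%, enantiomer giving 3R), Et2O, −30 °C; then TMSOTf, −30 → 0 °C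
Reagents that add atoms: trimethylaluminium C[Al](C)C; trimethylsilyl trifluoromethanesulfonate C[Si](C)(C)OS(=O)(=O)C(F)(F)F
Why: Copper-catalysed asymmetric conjugate addition (Feringa–Alexakis type) in which the chiral Cu–phosphoramidite complex delivers methyl to one enantioface of C8 (sets 8R, typically ≥90% ee for 2-substituted cyclohexenones), and O-silylation of the regiodefined enolate fixes the C9=C10 enol ether.

**Step 2**
Reactants: 3 (R)-trimethyl[(2,3-dimethylcyclohex-1-en-1-yl)oxy]silane; 4 methyl vinyl ketone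
Product: 5 (2S,3R)-2,3-dimethyl-2-(3-oxobutyl)cyclohexan-1-one
Conditions: TiCl4, CH2Cl2, −78 °C; aq. NaHCO3
Reagents that add atoms: none
Why: Mukaiyama–Michael addition in which the TiCl4-activated enone is attacked by C9 of the enol ether on the face anti to the adjacent C8 methyl group (the usual outcome for 2,3-dimethylcyclohexanone enolate equivalents), setting the quaternary C9 centre (9S) with the two methyl groups cis.

**Step 3**
Reactants: 5 (2S,3R)-2,3-dimethyl-2-(3-oxobutyl)cyclohexan-1-one
Product: 6 ethyl (E)-5-[(1S,2R)-1,2-dimethyl-6-oxocyclohexyl]-3-methylpent-2-enoate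
Conditions: (EtO)2P(O)CH2CO2Et, NaH, THF, 0 → 50 °C; minor Z isomer removed by chromatography
Reagents that add atoms: triethyl phosphonoacetate CCOC(=O)CP(=O)(OCC)OCC
Why: Horner–Wadsworth–Emmons olefination in which only the unhindered methyl ketone reacts (the ring ketone is flanked by the quaternary carbon) and the E-enoate is favoured (about 5:1 expected), with no stereocentre touched.

**Step 4**
Reactants: 6 ethyl (E)-5-[(1S,2R)-1,2-dimethyl-6-oxocyclohexyl]-3-methylpent-2-enoate
Product: 8 ethyl (E)-5-[(1S,6R)-1,6-dimethyl-2-(trifluoromethylsulfonyloxy)cyclohex-2-en-1-yl]-3-methylpent-2-enoate, via potassium enolate 7 (not isolated)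
Conditions: KHMDS, THF, −78 °C; Comins' reagent, −78 → −40 °C
Reagents that add atoms: Comins' reagent FC(F)(F)S(=O)(=O)N(c1ccc(Cl)cn1)S(=O)(=O)C(F)(F)F
Why: Kinetic enolisation and O-triflation, where the ring ketone can only enolise toward C5 because C9 is quaternary, the ketone α-CH2 is removed faster than the γ-protons of the enoate at −78 °C, and the enolate is trapped on oxygen as the C5=C10 enol triflate.

**Step 5**
Reactants: 8 ethyl (E)-5-[(1S,6R)-1,6-dimethyl-2-(trifluoromethylsulfonyloxy)cyclohex-2-en-1-yl]-3-methylpent-2-enoate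
Product: 9 (5R,6S)-6-[(E)-5-hydroxy-3-methylpent-3-en-1-yl]-5,6-dimethylcyclohex-1-en-1-yl trifluoromethanesulfonate
Conditions: DIBAL-H (2.3 equiv), CH2Cl2, −78 °C; Rochelle salt
Reagents that add atoms: none
Why: DIBAL-H 1,2-reduction of the α,β-unsaturated ester to the E-allylic alcohol, with the enol triflate inert at −78 °C and the olefin geometry retained.

**Step 6**
Reactants: 10 methyl 2-(bromomethyl)prop-2-enoate
Product: 11 methyl 2-methylidenepent-4-enoate
Conditions: CH2=CHMgBr, CuI (10 mol%), THF, −78 °C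
Reagents that add atoms: vinylmagnesium bromide C=C[Mg]Br
Why: Copper-catalysed SN2′ allylic substitution (addition–elimination) of the 2-(bromomethyl)acrylate by the vinyl Grignard reagent, which is far faster than attack on the ester at −78 °C.

**Step 7**
Reactants: 11 methyl 2-methylidenepent-4-enoate; 9 (5R,6S)-6-[(E)-5-hydroxy-3-methylpent-3-en-1-yl]-5,6-dimethylcyclohex-1-en-1-yl trifluoromethanesulfonate
Product: 13 methyl 5-[(5R,6S)-6-[(E)-5-hydroxy-3-methylpent-3-en-1-yl]-5,6-dimethylcyclohex-1-en-1-yl]-2-methylidenepentanoate, via B-alkyl-9-BBN adduct 12 (not isolated)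
Conditions: 11, 9-BBN, THF, 0 °C → rt; then 9, Pd(dppf)Cl2 (5 mol%), aq. K3PO4, DMF, 50 °C
Reagents that add atoms: none
Why: B-alkyl Suzuki–Miyaura coupling in which 9-BBN hydroborates the terminal monosubstituted olefin of 11 much faster than the electron-poor 1,1-disubstituted acrylate, boron goes to the terminal carbon, and Pd couples the alkylborane with the enol triflate (free hydroxyl tolerated, no stereocentre involved).

**Step 8 (key step)**
Reactants: 13 methyl 5-[(5R,6S)-6-[(E)-5-hydroxy-3-methylpent-3-en-1-yl]-5,6-dimethylcyclohex-1-en-1-yl]-2-methylidenepentanoate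
Product: 16 methyl (1S,5S,6R,8aS)-5-[(E)-5-hydroxy-3-methylpent-3-en-1-yl]-1,5,6-trimethyl-1,2,3,5,6,7,8,8a-octahydronaphthalene-1-carboxylate, via C4 ester radical 14 (not isolated), via C10 ring radical 15 (not isolated)
Conditions: Co(dmgBF2)2(H2O)2 (7 mol%), H2 (6 atm), benzene (0.02 M), 50 °C; diastereomers separated by chromatography
Reagents that add atoms: none
Why: Proposed new method: the cobaloxime hydride formed under H2 transfers H• reversibly to the electron-poor 1,1-disubstituted acrylate (the only good H• acceptor in 13) to give tertiary α-ester radical 14, which closes 6-endo on the less substituted C5 of the C5=C10 olefin (attack at C10 would build a spiro quaternary carbon next to quaternary C9), and tertiary radical 15 returns H• from the unhindered C1–H to Co(II), fixing the Δ1(10) olefin and regenerating Co–H in a redox-neutral cycloisomerisation; C4 and C5 are set in a chair-like transition state in which the C4–C5 bond is expected to form on the face of C5 anti to the pseudo-axial C9 side chain (5-H β) with the ester in the outer pseudo-equatorial position and the new methyl pseudo-axial (ester cis to 5-H), giving (4S,5S) as the expected main isomer; the closest known reaction type is the Norton-type Co–H/Cr–H-initiated radical cyclisation of α-substituted acrylates and Co-salen HAT cycloisomerisation, extended here to a 6-endo closure onto an unactivated ring olefin.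

**Step 9**
Reactants: 16 methyl (1S,5S,6R,8aS)-5-[(E)-5-hydroxy-3-methylpent-3-en-1-yl]-1,5,6-trimethyl-1,2,3,5,6,7,8,8a-octahydronaphthalene-1-carboxylate
Product: 17 (1S,5S,6R,8aS)-5-[(E)-5-hydroxy-3-methylpent-3-en-1-yl]-1,5,6-trimethyl-1,2,3,5,6,7,8,8a-octahydronaphthalene-1-carboxylic acid
Conditions: KOSiMe3 (4 equiv), THF, 65 °C; then aq. HCl to pH 3, 0 °C
Reagents that add atoms: none
Why: Anhydrous silanolate ester cleavage in which potassium trimethylsilanolate converts the hindered methyl ester into the carboxylate under non-aqueous conditions that leave both olefins and all stereocentres untouched.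

**Step 10**
Reactants: 17 (1S,5S,6R,8aS)-5-[(E)-5-hydroxy-3-methylpent-3-en-1-yl]-1,5,6-trimethyl-1,2,3,5,6,7,8,8a-octahydronaphthalene-1-carboxylic acid
Product: 18 (1S,5S,6R,8aS)-1,5,6-trimethyl-5-[(E)-3-methyl-5-(propanoyloxy)pent-3-en-1-yl]-1,2,3,5,6,7,8,8a-octahydronaphthalene-1-carboxylic acid
Conditions: (EtCO)2O (1.5 equiv), pyridine, DMAP (5 mol%), CH2Cl2, 0 °C → rt; aqueous work-up
Reagents that add atoms: propionic anhydride CCC(=O)OC(=O)CC
Why: DMAP-catalysed O-acylation in which the primary allylic alcohol is esterified selectively while the hindered tertiary carboxylic acid is not acylated productively (any mixed anhydride is hydrolysed on work-up), with no stereocentre affected.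

**Compound list**
1 | 2-methylcyclohex-2-en-1-one | CC1=CCCCC1=O | starting material
2 | dimethylaluminium (R)-2,3-dimethylcyclohex-1-en-1-olate | CC1=C(O[Al](C)C)CCC[C@H]1C | intermediate
3 | (R)-trimethyl[(2,3-dimethylcyclohex-1-en-1-yl)oxy]silane | CC1=C(O[Si](C)(C)C)CCC[C@H]1C | intermediate
4 | methyl vinyl ketone (but-3-en-2-one) | CC(=O)C=C | starting material
5 | (2S,3R)-2,3-dimethyl-2-(3-oxobutyl)cyclohexan-1-one | CC(=O)CC[C@]1(C)C(=O)CCC[C@H]1C | intermediate
6 | ethyl (E)-5-[(1S,2R)-1,2-dimethyl-6-oxocyclohexyl]-3-methylpent-2-enoate | CCOC(=O)/C=C(\C)CC[C@]1(C)C(=O)CCC[C@H]1C | intermediate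
7 | potassium (5R,6S)-6-[(E)-5-ethoxy-3-methyl-5-oxopent-3-en-1-yl]-5,6-dimethylcyclohex-1-en-1-olate | CCOC(=O)/C=C(\C)CC[C@]1(C)C([O-])=CCC[C@H]1C.[K+] | intermediate
8 | ethyl (E)-5-[(1S,6R)-1,6-dimethyl-2-(trifluoromethylsulfonyloxy)cyclohex-2-en-1-yl]-3-methylpent-2-enoate | CCOC(=O)/C=C(\C)CC[C@]1(C)C(OS(=O)(=O)C(F)(F)F)=CCC[C@H]1C | intermediate
9 | (5R,6S)-6-[(E)-5-hydroxy-3-methylpent-3-en-1-yl]-5,6-dimethylcyclohex-1-en-1-yl trifluoromethanesulfonate | OC/C=C(\C)CC[C@]1(C)C(OS(=O)(=O)C(F)(F)F)=CCC[C@H]1C | intermediate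
10 | methyl 2-(bromomethyl)prop-2-enoate | C=C(CBr)C(=O)OC | starting material
11 | methyl 2-methylidenepent-4-enoate | C=CCC(=C)C(=O)OC | intermediate
12 | methyl 5-(9-borabicyclo[3.3.1]nonan-9-yl)-2-methylidenepentanoate | COC(=O)C(=C)CCCB1C2CCCC1CCC2 | intermediate
13 | methyl 5-[(5R,6S)-6-[(E)-5-hydroxy-3-methylpent-3-en-1-yl]-5,6-dimethylcyclohex-1-en-1-yl]-2-methylidenepentanoate | OC/C=C(\C)CC[C@]1(C)C(CCCC(=C)C(=O)OC)=CCC[C@H]1C | intermediate
14 | tertiary α-ester radical at C4 formed by H• addition to the acrylate of 13 | OC/C=C(\C)CC[C@]1(C)C(CCC[C](C)C(=O)OC)=CCC[C@H]1C | intermediate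
15 | cyclised tertiary radical at C10 (ring A closed, C4 and C5 set) | OC/C=C(\C)CC[C@]1(C)[C]2CCC[C@](C)(C(=O)OC)[C@H]2CC[C@H]1C | intermediate
16 | methyl (1S,5S,6R,8aS)-5-[(E)-5-hydroxy-3-methylpent-3-en-1-yl]-1,5,6-trimethyl-1,2,3,5,6,7,8,8a-octahydronaphthalene-1-carboxylate | OC/C=C(\C)CC[C@]1(C)C2=CCC[C@](C)(C(=O)OC)[C@H]2CC[C@H]1C | intermediate
17 | (1S,5S,6R,8aS)-5-[(E)-5-hydroxy-3-methylpent-3-en-1-yl]-1,5,6-trimethyl-1,2,3,5,6,7,8,8a-octahydronaphthalene-1-carboxylic acid | OC/C=C(\C)CC[C@]1(C)C2=CCC[C@](C)(C(=O)O)[C@H]2CC[C@H]1C | intermediate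
18 | (1S,5S,6R,8aS)-1,5,6-trimethyl-5-[(E)-3-methyl-5-(propanoyloxy)pent-3-en-1-yl]-1,2,3,5,6,7,8,8a-octahydronaphthalene-1-carboxylic acid | CCC(=O)OC/C=C(\C)CC[C@]1(C)C2=CCC[C@](C)(C(=O)O)[C@H]2CC[C@H]1C | target

**Step count:** 10 steps in total; longest linear sequence 9 steps (steps 1–5 and 7–10; step 6 is a one-step side branch).

**Steps most likely to fail**

Step 8 is the weakest point. The 6-endo closure of a tertiary α-ester radical onto an unactivated trisubstituted olefin is slow, so hydrogenation or isomerisation of the acrylate can compete. The C4/C5 selectivity is also uncertain: the facial bias at C5 from the C9 substituents is small, and the C4 epimer (ester trans to 5-H) may well predominate, as it does in related Mn(III) β-keto ester closures. The fallback sets out from 9 and returns at 17, replacing the radical closure by a cycloaddition. Stille coupling of 9 with tributyl(vinyl)stannane (Pd(PPh3)4, LiCl, THF, 65 °C) gives the diene alcohol (E)-5-[(1S,6R)-2-ethenyl-1,6-dimethylcyclohex-2-en-1-yl]-3-methylpent-2-en-1-ol F1. A Diels–Alder reaction with methacrolein under a chiral oxazaborolidinium Lewis acid (CH2Cl2, −78 °C) then gives the aldehyde (1S,5S,6R,8aS)-5-[(E)-5-hydroxy-3-methylpent-3-en-1-yl]-1,5,6-trimethyl-1,2,3,5,6,7,8,8a-octahydronaphthalene-1-carbaldehyde F2; the catalyst selects the diene face, the regiochemistry is "ortho", and the exo mode puts the formyl group cis to 5-H. Pinnick oxidation (NaClO2, NaH2PO4, 2-methylbut-2-ene, t-BuOH/H2O) gives 17.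

Step 7 can fail through conjugate reduction of the acrylate of 11 by 9-BBN or through protodeboronation of the functionalised alkylborane. The fallback sets out from 9 and returns at 13, moving the hydroboration to a substrate that carries no acrylate. Suzuki coupling of 9 with potassium allyltrifluoroborate (Pd(dppf)Cl2, Cs2CO3, THF/H2O) gives the allyl compound (E)-5-[(1S,6R)-1,6-dimethyl-2-(prop-2-en-1-yl)cyclohex-2-en-1-yl]-3-methylpent-2-en-1-ol F3. 9-BBN (2.2 equiv, the excess is taken up by the hydroxyl) adds only to the terminal olefin to give the borane (E)-5-[(1S,6R)-2-[3-(9-borabicyclo[3.3.1]nonan-9-yl)propyl]-1,6-dimethylcyclohex-2-en-1-yl]-3-methylpent-2-en-1-ol F4, which is coupled with methyl 2-bromoacrylate (Pd(dppf)Cl2, aq. K3PO4) to give 13.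

Step 4 can fail through γ-deprotonation of the enoate or intramolecular Michael addition of the ketone enolate to it. The fallback sets out from 5 and returns at 8, so that no enoate is present during enolisation. Selective ketalisation of the methyl ketone of 5 (ethylene glycol, PPTS, benzene, reflux) gives (2S,3R)-2,3-dimethyl-2-[2-(2-methyl-1,3-dioxolan-2-yl)ethyl]cyclohexan-1-one F5. KHMDS and Comins' reagent then give the ketal triflate (5R,6S)-5,6-dimethyl-6-[2-(2-methyl-1,3-dioxolan-2-yl)ethyl]cyclohex-1-en-1-yl trifluoromethanesulfonate F6. Mild acid (PPTS, wet acetone) releases the keto triflate (5R,6S)-5,6-dimethyl-6-(3-oxobutyl)cyclohex-1-en-1-yl trifluoromethanesulfonate F7, and HWE olefination with triethyl phosphonoacetate gives 8.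

**Further compounds**
F1 | step 8 | (E)-5-[(1S,6R)-2-ethenyl-1,6-dimethylcyclohex-2-en-1-yl]-3-methylpent-2-en-1-ol | OC/C=C(\C)CC[C@]1(C)C(C=C)=CCC[C@H]1C
F2 | step 8 | (1S,5S,6R,8aS)-5-[(E)-5-hydroxy-3-methylpent-3-en-1-yl]-1,5,6-trimethyl-1,2,3,5,6,7,8,8a-octahydronaphthalene-1-carbaldehyde | OC/C=C(\C)CC[C@]1(C)C2=CCC[C@](C)(C=O)[C@H]2CC[C@H]1C
F3 | step 7 | (E)-5-[(1S,6R)-1,6-dimethyl-2-(prop-2-en-1-yl)cyclohex-2-en-1-yl]-3-methylpent-2-en-1-ol | OC/C=C(\C)CC[C@]1(C)C(CC=C)=CCC[C@H]1C
F4 | step 7 | (E)-5-[(1S,6R)-2-[3-(9-borabicyclo[3.3.1]nonan-9-yl)propyl]-1,6-dimethylcyclohex-2-en-1-yl]-3-methylpent-2-en-1-ol | OC/C=C(\C)CC[C@]1(C)C(CCCB2C3CCCC2CCC3)=CCC[C@H]1C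
F5 | step 4 | (2S,3R)-2,3-dimethyl-2-[2-(2-methyl-1,3-dioxolan-2-yl)ethyl]cyclohexan-1-one | CC1(CC[C@]2(C)C(=O)CCC[C@H]2C)OCCO1
F6 | step 4 | (5R,6S)-5,6-dimethyl-6-[2-(2-methyl-1,3-dioxolan-2-yl)ethyl]cyclohex-1-en-1-yl trifluoromethanesulfonate | CC1(CC[C@]2(C)C(OS(=O)(=O)C(F)(F)F)=CCC[C@H]2C)OCCO1
F7 | step 4 | (5R,6S)-5,6-dimethyl-6-(3-oxobutyl)cyclohex-1-en-1-yl trifluoromethanesulfonate | CC(=O)CC[C@]1(C)C(OS(=O)(=O)C(F)(F)F)=CCC[C@H]1C
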